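## The problem

Isocycloheterophyllin 29 is a flavone (benzenoid ring A, pyranone ring C, aryl ring B) that carries two further rings: a 2,2-dimethylpyran (ring D) fused through O7 and C8, and an oxepine (ring E) that ties C3 to the C2′ oxygen of ring B through a CH2–C(=CMe2)–O bridge (C1″, C2″, C3″). There is no stereocentre, so the whole difficulty lies in regiochemistry and functional-group tolerance. Ring A is fully substituted: three oxygens with three different fates (free hydroxyl on C5, ring D ether on C7, pyranone oxygen on C8a) alternate with three different carbon substituents (acyl carbon on C4a, prenyl on C6, ring D carbon on C8). A phloroglucinol starting point would leave all six positions to be told apart by selectivity alone. Ring E contains a tetrasubstituted aryl enol ether whose double bond must stay exocyclic (C2″=C3″), and it is sensitive to aqueous acid. The ring B catechol oxidises easily, above all as its phenoxide, and the prenyl and chromene double bonds exclude hydrogenolysis, strong protic acid and electrophilic halogen late in the route. The feature that opens the key step is the pattern of ring A itself, oxygen on C5, C7 and C8a with the prenyl group on C6 between two of them: a vinylketene (supplying C7, C8, C8a and C4a) and a prenyl-substituted ynol ether (supplying C6 and C5) give exactly this pattern on benzannulation, with each oxygen arriving in a different state.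

## Retrosynthesis

**29 from 28.** The last operation is fixed first: the three phenols of 29 are released from the tris(triisopropylsilyl) ether 28 by fluoride. No skeletal bond is cut, but the choice sets the protecting-group scheme. Fluoride leaves the enol ether of ring E, the prenyl group and ring D untouched, which acid-labile or hydrogenolysable groups on the catechol would not allow. The forward step only needs buffering, so that the catechol never stands as a free phenoxide.

**28 from 27.** Ring E is opened at the O–C2″ bond. This leads to the 2′-hydroxyflavone 27, which carries a 2-bromo-3-methylbut-2-enyl group on C3. The neighbouring cuts (dehydration of a tertiary alcohol next to the aryl ether, or migration of an isopropenyl double bond into conjugation) would leave the position of the double bond to be decided at the very end. The alkenyl bromide fixes it from the start. Precursor 27 has one ring less and no enol ether. The forward reaction must close a seven-membered ring by C–O coupling at a fully substituted alkenyl carbon.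

**27 from 21 and 24.** Ring C is opened at O1–C2 and the C3–C1″ bond is cut. This gives the 1,3-diketone 21 and the allylic dibromide 24, joined forward by C-alkylation to 25 and closed by acid through the methoxymethyl flavone 26. Putting the side chain on a finished flavone would need C3 metalation or halogenation in the presence of three alkenes, so the enolisable diketone is the better place. Dibromide 24 comes in one step from 3-methylbuta-1,2-diene 22 through its tertiary allylic isomer 23. The forward ring closure needs the C8a hydroxyl to be the only free phenol, and the 2′-oxygen to be unmasked only after ring C exists.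

**21 from 15 and 19.** The C2–C3 bond is cut between the ortho-hydroxyacetophenone 15 and the ring B acid 19, which is activated as chloride 20. This is the most convergent cut of the flavone: ring A with ring D attached on one side, ring B on the other. Acid 19 is reached from 2,4,5-trihydroxybenzaldehyde 16 through the bis-silyl ether 17 and the methoxymethyl ether 18. The 2-oxygen is protected differently from the catechol so that it alone can be freed for ring E.

**15 from 13.** The free C8a hydroxyl of 15 goes back to the ethyl ether 14, and the acetyl group of 14 (C4a–C4 bond) goes back to chromene 13. Chromene 13 has a single aryl C–H, so the acylation has no regiochemical choice. The ketone then directs removal of the ethyl group from the oxygen beside it, while the silyl ether on the other side stays.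

**13 from 10 and 11.** Ring D is cut at its C8–C and O7–C bonds, giving phenol 10 and 3-methylbut-2-enal 11; forward, the annulation passes through ortho-quinone methide 12. Phenol 10 has one free hydroxyl and one free ortho position, so the annulation has one possible outcome. Doing it before the acylation leaves C4a as the only place for the acetyl group.

**10 from 4 and 5.** Ring A is cut at C6–C7, C4a–C5 and C7–C8. The fragments are the siloxyalkyne 4 and 3-ethoxycyclobut-2-en-1-one 5, which react through vinylketene 6, vinylcyclobutenone 7, dienylketene 8 and dienone 9. A stepwise build-up from a phloroglucinol would need three selective O-functionalisations and a selective C-prenylation. The benzannulation delivers prenyl on C6, silyl on O5, ethyl on O8a and hydrogen on O7 in one step from two small pieces. It needs the [2+2] step to follow the polarity of the ynol ether.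

**4 from 1.** The siloxyalkyne is cut at O–Si and at the alkyne carbon that is inserted as a one-carbon unit between the prenyl group and the former carboxyl carbon. It goes back to ethyl 4-methylpent-3-enoate 1 through enolate 2 and ynolate 3 in one flask.

## Roads not taken

**Alternative 1:** Ring E would be closed at the O–C2′ bond by oxidation. The substrate is the catechol flavone A1, which has rings A, C and D complete, a 3,4-dihydroxyphenyl ring B and a 2-hydroxy-3-methylbut-3-enyl chain on C3. Ag2O oxidises A1 to its ortho-quinone, and the secondary alcohol adds to the ring carbon that becomes C2′, with re-aromatisation to the racemic isopropenyl allyl ether A2.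
- Merits: ring B of A1 needs no oxygen at C2′ and no orthogonal protecting group, the closure runs at room temperature, and the hindered alkenyl C–O coupling of the chosen plan is avoided. In these respects the road is shorter and gentler.
- Weak points: the quinone can also be attacked at the other carbon next to C1′ (C6′ of the target numbering), and the oxidant meets a free 5-hydroxyl and an electron-rich chromene. A2 is still not the target: its double bond must be moved into conjugation with oxygen without touching the prenyl group or ring D, and that isomerisation of a hindered 1,1-disubstituted allyl ether is open-ended. The plan also says nothing about ring A.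
- Comparison: the chosen route pays with a demanding copper coupling. In return the double bond position is fixed by the bromide, and ring A is solved in the same plan.

**Alternative 2:** Rings C and E would be formed together. Pd(PPh3)4 ionises the allylic carbonate of ynone A3, a ring A phenoxide adds to the palladium-bound alkyne at C2, and the alkenyl–allyl palladium intermediate forms the C3–CH2 bond, giving A4.
- Merits: two rings from one catalytic step on a linear precursor, and the enol ether enters ready-made. For rings C and E this is better in step count and in risk than the chosen separate closures.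
- Weak points: A4 has hydrogen at C6 and C8. Prenyl and ring D must then be added to a 5,7-dioxygenated flavone in the presence of the enol ether, and C6 versus C8 selectivity in such prenylations is poor. Direct O-allylation of the phenoxide by the allyl palladium species competes with the cascade.
- Comparison: the chosen route is less elegant at rings C and E, but ring A leaves its first step with every position already assigned.

**Alternative 3:** Ring A would be made last, by a polyketide-type closure. Mg(OMe)2 enolises the side-chain ketone of pyranone A5 at the prenyl-bearing methylene (C6), which attacks the ester carbon (C5) to give the 5,7-dihydroxy-6-prenyl flavone A6.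
- Merits: the 6-prenyl-5,7-diol pattern forms with complete regiocontrol and with both hydroxyls free. The ethyl/silyl differentiation and the BCl3 step of the chosen route have no counterpart here, and the later chromene annulation at C8 is reliable because the 5-hydroxyl is chelated. On ring A protecting groups this road is clearly better.
- Weak points: A5 is a fully substituted pyranone that already contains ring E, so the acid-sensitive enol ether is carried through a long linear assembly. The methylene between pyranone and ketone (C8) is more acidic than C6 and invites aldol side reactions.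
- Comparison: the chosen route makes ring A in one step from two small fragments, at the start, on a scale where failure is cheap.

Key step: step 2

Remark on the chemistry: 1, 5, 11, 16 and 22 are taken as purchasable. Compounds 7 and 25 are racemic; their stereocentres disappear downstream and the target has none. Ring positions are given in flavone numbering where stated, and otherwise in the numbering of the name.

## Route

Step 1
Reactants: 1 ethyl 4-methylpent-3-enoate
Product: 4 5-methyl-1-(triisopropylsilyloxy)hex-4-en-1-yne, via lithium dibromoenolate 2 (not isolated), via lithium ynolate 3 (not isolated)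
Conditions: CH2Br2, LiTMP (2.2 equiv), THF, −78 °C; n-BuLi, −78 °C → rt; TIPSCl, −78 °C → rt
Reagents that add atoms: dibromomethane BrCBr; chlorotriisopropylsilane CC(C)[Si](Cl)(C(C)C)C(C)C
Why: Kowalski ester homologation: dibromomethyllithium adds to the ester, the dibromomethyl ketone is enolised to 2, bromine–lithium exchange triggers 1,2-migration of the alkyl group to give ynolate 3, and the bulky chlorosilane silylates 3 on oxygen, not carbon; addition is run at −78 °C because the α-CH2 of this β,γ-unsaturated ester is unusually acidic.

Step 2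
Reactants: 4 5-methyl-1-(triisopropylsilyloxy)hex-4-en-1-yne; 5 3-ethoxycyclobut-2-en-1-one
Product: 10 5-ethoxy-2-(3-methylbut-2-enyl)-3-(triisopropylsilyloxy)phenol, via vinylketene 6 (not isolated), via vinylcyclobutenone 7 (not isolated), via dienylketene 8 (not isolated), via cyclohexadienone 9 (not isolated)
Conditions: 5 (1.3 equiv), PhMe, 80 → 110 °C, sealed vessel, argon
Reagents that add atoms: none
Why: Thermal four-electron electrocyclic opening of 5 gives vinylketene 6. The electron-rich ynol ether 4 adds to the ketene C=C in a [2+2] cycloaddition in which its nucleophilic, prenyl-bearing carbon bonds to the electrophilic ketene carbonyl carbon (C6–C7) and its oxygen-bearing carbon to the ketene α-carbon (C4a–C5), giving 7. Ring strain drives a second four-electron opening to dienylketene 8, whose six-electron disrotatory electrocyclisation forms C7–C8 and closes ring A as dienone 9; tautomerisation to phenol 10 makes the cascade irreversible. This is the Danheiser benzannulation in its siloxyalkyne form, which is known to give resorcinol monosilyl ethers; the alkoxy group on the cyclobutenone is the only departure from the usual alkyl- or aryl-substituted partners. Ring A is closed as a six-membered carbocycle by a pericyclic closure and no stereocentre is created. The step needs one orientation in the [2+2] event, secured by the polarity of the ynol ether, and reaction at the alkyne rather than the prenyl double bond, secured by the far higher nucleophilicity of the ynol ether towards ketenes. The product carries silyl on O5, hydrogen on O7, ethyl on O8a and aryl hydrogens only at C8 and C4a.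

Step 3
Reactants: 10 5-ethoxy-2-(3-methylbut-2-enyl)-3-(triisopropylsilyloxy)phenol; 11 3-methylbut-2-enal
Product: 13 5-ethoxy-2,2-dimethyl-8-(3-methylbut-2-enyl)-7-(triisopropylsilyloxy)-2H-chromene, via ortho-quinone methide 12 (not isolated)
Conditions: 11 (2 equiv), ethylenediammonium diacetate (10 mol%), xylene, 140 °C
Reagents that add atoms: none
Why: Amine-salt-catalysed chromene annulation (formal [3+3]): iminium activation of the enal, C-alkylation at the only free ortho position (C8 of the flavone), loss of water to ortho-quinone methide 12 and oxa-six-electron electrocyclisation; the other ortho position is blocked by the prenyl group.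

Step 4
Reactants: 13 5-ethoxy-2,2-dimethyl-8-(3-methylbut-2-enyl)-7-(triisopropylsilyloxy)-2H-chromene
Product: 14 1-[5-ethoxy-2,2-dimethyl-8-(3-methylbut-2-enyl)-7-(triisopropylsilyloxy)-2H-chromen-6-yl]ethanone
Conditions: AcCl, SnCl4, CH2Cl2, −78 °C
Reagents that add atoms: acetyl chloride CC(Cl)=O
Why: Friedel–Crafts acetylation at the single remaining aryl C–H, which lies ortho to two oxygens and para to the ring D oxygen and should be far more nucleophilic than the alkenes; low temperature and a mild Lewis acid spare the silyl ether, the prenyl group and the chromene.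

Step 5
Reactants: 14 1-[5-ethoxy-2,2-dimethyl-8-(3-methylbut-2-enyl)-7-(triisopropylsilyloxy)-2H-chromen-6-yl]ethanone
Product: 15 1-[5-hydroxy-2,2-dimethyl-8-(3-methylbut-2-enyl)-7-(triisopropylsilyloxy)-2H-chromen-6-yl]ethanone
Conditions: BCl3 (1.5 equiv), CH2Cl2, −78 → −20 °C; aq. NaHCO3
Reagents that add atoms: none
Why: Chelation-controlled ether cleavage: BCl3 binds the ketone and the ortho ethoxy oxygen in a six-membered chelate and chloride removes the ethyl group, whereas the bulky, weakly basic silyloxy oxygen on the other side should not take part; the liberated hydroxyl is not next to the prenyl group, so no chroman can form.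

Step 6
Reactants: 16 2,4,5-trihydroxybenzaldehyde
Product: 17 2-hydroxy-4,5-bis(triisopropylsilyloxy)benzaldehyde
Conditions: TIPSCl (2.1 equiv), imidazole, DMF, 0 °C → rt
Reagents that add atoms: chlorotriisopropylsilane CC(C)[Si](Cl)(C(C)C)C(C)C
Why: Selective silylation: the 2-hydroxyl is hydrogen-bonded to the aldehyde and much less reactive than the 4- and 5-hydroxyls, as in the standard 4-O-protection of 2,4-dihydroxybenzaldehydes.

Step 7
Reactants: 17 2-hydroxy-4,5-bis(triisopropylsilyloxy)benzaldehyde
Product: 18 2-(methoxymethoxy)-4,5-bis(triisopropylsilyloxy)benzaldehyde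
Conditions: MOMCl, i-Pr2NEt, CH2Cl2, 0 °C → rt
Reagents that add atoms: chloromethyl methyl ether COCCl
Why: Standard acetal protection of the remaining chelated phenol; the methoxymethyl ether is stable to the strong bases used later and can be removed by acid without loss of aryl triisopropylsilyl ethers.

Step 8
Reactants: 18 2-(methoxymethoxy)-4,5-bis(triisopropylsilyloxy)benzaldehyde
Product: 19 2-(methoxymethoxy)-4,5-bis(triisopropylsilyloxy)benzoic acid
Conditions: NaClO2, NaH2PO4, 2-methylbut-2-ene, t-BuOH/H2O, rt
Reagents that add atoms: sodium chlorite [Na+].[O-]Cl=O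
Why: Pinnick oxidation of the aryl aldehyde to the acid; the alkene scavenger removes hypochlorous acid so that the electron-rich ring is not chlorinated.

Step 9
Reactants: 15 1-[5-hydroxy-2,2-dimethyl-8-(3-methylbut-2-enyl)-7-(triisopropylsilyloxy)-2H-chromen-6-yl]ethanone; 19 2-(methoxymethoxy)-4,5-bis(triisopropylsilyloxy)benzoic acid
Product: 21 1-[5-hydroxy-2,2-dimethyl-8-(3-methylbut-2-enyl)-7-(triisopropylsilyloxy)-2H-chromen-6-yl]-3-[2-(methoxymethoxy)-4,5-bis(triisopropylsilyloxy)phenyl]propane-1,3-dione, via acid chloride 20 (not isolated)
Conditions: 19, 1-chloro-N,N,2-trimethylprop-1-en-1-amine, CH2Cl2, 0 °C → rt; 15, LiHMDS (3.2 equiv), THF, −78 °C, then 20, −78 °C → rt; aq. NH4Cl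
Reagents that add atoms: none
Why: Claisen-type acylation of the lithium dianion (phenoxide plus enolate) of an ortho-hydroxyacetophenone with an aroyl chloride, the one-flask variant of the Baker–Venkataraman route to 1,3-diketones; any O-aroyl ester formed rearranges under the excess base, and the acid chloride is made under neutral conditions so that the acetal survives.

Step 10
Reactants: 22 3-methylbuta-1,2-diene
Product: 24 1,2-dibromo-3-methylbut-2-ene, via tertiary allylic dibromide 23 (not isolated)
Conditions: Br2 (1.0 equiv), CH2Cl2, −78 °C; then LiBr (cat.), acetone, rt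
Reagents that add atoms: bromine BrBr
Why: Electrophilic bromination of an allene takes place once, with bromine going to the central carbon, and bromide-catalysed allylic transposition converts the kinetically formed tertiary bromide 23 into the more stable primary bromide with the tetrasubstituted double bond; the vinylic bromine deactivates the product towards a second addition.

Step 11
Reactants: 21 1-[5-hydroxy-2,2-dimethyl-8-(3-methylbut-2-enyl)-7-(triisopropylsilyloxy)-2H-chromen-6-yl]-3-[2-(methoxymethoxy)-4,5-bis(triisopropylsilyloxy)phenyl]propane-1,3-dione; 24 1,2-dibromo-3-methylbut-2-ene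
Product: 25 2-(2-bromo-3-methylbut-2-enyl)-1-[5-hydroxy-2,2-dimethyl-8-(3-methylbut-2-enyl)-7-(triisopropylsilyloxy)-2H-chromen-6-yl]-3-[2-(methoxymethoxy)-4,5-bis(triisopropylsilyloxy)phenyl]propane-1,3-dione (racemic)
Conditions: K2CO3, acetone, rt → 40 °C
Reagents that add atoms: none
Why: C-alkylation of a 1,3-diketone with a reactive primary allylic bromide under mild carbonate conditions; the vinylic bromide is inert, and the new stereocentre is formed as a racemate and disappears in step 12.

Step 12
Reactants: 25 2-(2-bromo-3-methylbut-2-enyl)-1-[5-hydroxy-2,2-dimethyl-8-(3-methylbut-2-enyl)-7-(triisopropylsilyloxy)-2H-chromen-6-yl]-3-[2-(methoxymethoxy)-4,5-bis(triisopropylsilyloxy)phenyl]propane-1,3-dione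
Product: 27 3-(2-bromo-3-methylbut-2-enyl)-2-[2-hydroxy-4,5-bis(triisopropylsilyloxy)phenyl]-8,8-dimethyl-6-(3-methylbut-2-enyl)-5-(triisopropylsilyloxy)-4H,8H-pyrano[2,3-h]chromen-4-one, via methoxymethyl flavone 26 (not isolated)
Conditions: p-TsOH·H2O (10 mol%), PhMe, 60 °C; then conc. HCl, MeOH, 45 °C
Reagents that add atoms: none
Why: Acid-catalysed cyclodehydration of the 2-alkyl-1,3-diketone through its hemiketal gives the 3-substituted flavone 26, the C8a hydroxyl being the only free phenol at that point; methanolic acid then removes the methoxymethyl group after ring C is closed, so that the ring B hydroxyl cannot compete for the diketone.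

Step 13
Reactants: 27 3-(2-bromo-3-methylbut-2-enyl)-2-[2-hydroxy-4,5-bis(triisopropylsilyloxy)phenyl]-8,8-dimethyl-6-(3-methylbut-2-enyl)-5-(triisopropylsilyloxy)-4H,8H-pyrano[2,3-h]chromen-4-one
Product: 28 5,4′,5′-tris-O-(triisopropylsilyl)isocycloheterophyllin
Conditions: CuI (20 mol%), N,N-dimethylglycine hydrochloride (40 mol%), Cs2CO3, 1,4-dioxane, 90 °C
Reagents that add atoms: none
Why: Ullmann-type C–O coupling of a phenol with an alkenyl bromide under CuI–amino acid catalysis, run intramolecularly; the C2′ oxygen and the bromoalkene on C3 are held close across the C2–C1′ bond, the closure is seven-membered, and the position of the enol ether double bond is fixed by the bromide.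

Step 14
Reactants: 28 5,4′,5′-tris-O-(triisopropylsilyl)isocycloheterophyllin
Product: 29 isocycloheterophyllin
Conditions: TBAF, AcOH, THF, 0 °C → rt, argon
Reagents that add atoms: none
Why: Fluoride cleavage of aryl silyl ethers, buffered with acetic acid so that the catechol is released as the neutral phenol and not as an air-sensitive phenoxide; the enol ether, the prenyl group and the chromene are inert to fluoride.

## Compound list

1 | ethyl 4-methylpent-3-enoate | CCOC(=O)CC=C(C)C | starting material
2 | lithium dibromoenolate: lithium 1,1-dibromo-5-methylhexa-1,4-dien-2-olate (formed in the flask) | [Li]OC(=C(Br)Br)CC=C(C)C | intermediate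
3 | lithium ynolate: lithium 5-methylhex-4-en-1-yn-1-olate (formed in the flask) | [Li]OC#CCC=C(C)C | intermediate
4 | 5-methyl-1-(triisopropylsilyloxy)hex-4-en-1-yne | CC(C)=CCC#CO[Si](C(C)C)(C(C)C)C(C)C | intermediate
5 | 3-ethoxycyclobut-2-en-1-one | CCOC1=CC(=O)C1 | starting material
6 | vinylketene: 3-ethoxybuta-1,3-dien-1-one (formed in the flask) | C=C(OCC)C=C=O | intermediate
7 | vinylcyclobutenone: 4-(1-ethoxyethenyl)-2-(3-methylbut-2-enyl)-3-(triisopropylsilyloxy)cyclobut-2-en-1-one, racemic (formed in the flask) | O=C1C(CC=C(C)C)=C(O[Si](C(C)C)(C(C)C)C(C)C)C1C(=C)OCC | intermediate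
8 | dienylketene: (3E)-5-ethoxy-2-(3-methylbut-2-enyl)-3-(triisopropylsilyloxy)hexa-1,3,5-trien-1-one (formed in the flask) | O=C=C(CC=C(C)C)/C(O[Si](C(C)C)(C(C)C)C(C)C)=C\C(OCC)=C | intermediate
9 | cyclohexadienone: 5-ethoxy-2-(3-methylbut-2-enyl)-3-(triisopropylsilyloxy)cyclohexa-2,4-dien-1-one (formed in the flask) | O=C1CC(OCC)=CC(O[Si](C(C)C)(C(C)C)C(C)C)=C1CC=C(C)C | intermediate
10 | 5-ethoxy-2-(3-methylbut-2-enyl)-3-(triisopropylsilyloxy)phenol | CC(C)=CCc1c(O)cc(OCC)cc1O[Si](C(C)C)(C(C)C)C(C)C | intermediate
11 | 3-methylbut-2-enal | CC(C)=CC=O | starting material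
12 | ortho-quinone methide: (6Z)-5-ethoxy-6-(3-methylbut-2-enylidene)-2-(3-methylbut-2-enyl)-3-(triisopropylsilyloxy)cyclohexa-2,4-dien-1-one (formed in the flask) | CC(C)=C/C=C1/C(OCC)=CC(O[Si](C(C)C)(C(C)C)C(C)C)=C(CC=C(C)C)C1=O | intermediate
13 | 5-ethoxy-2,2-dimethyl-8-(3-methylbut-2-enyl)-7-(triisopropylsilyloxy)-2H-chromene | CCOc1cc(O[Si](C(C)C)(C(C)C)C(C)C)c(CC=C(C)C)c2OC(C)(C)C=Cc12 | intermediate
14 | 1-[5-ethoxy-2,2-dimethyl-8-(3-methylbut-2-enyl)-7-(triisopropylsilyloxy)-2H-chromen-6-yl]ethanone | CCOc1c(C(C)=O)c(O[Si](C(C)C)(C(C)C)C(C)C)c(CC=C(C)C)c2OC(C)(C)C=Cc12 | intermediate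
15 | 1-[5-hydroxy-2,2-dimethyl-8-(3-methylbut-2-enyl)-7-(triisopropylsilyloxy)-2H-chromen-6-yl]ethanone | CC(=O)c1c(O)c2C=CC(C)(C)Oc2c(CC=C(C)C)c1O[Si](C(C)C)(C(C)C)C(C)C | intermediate
16 | 2,4,5-trihydroxybenzaldehyde | O=Cc1cc(O)c(O)cc1O | starting material
17 | 2-hydroxy-4,5-bis(triisopropylsilyloxy)benzaldehyde | O=Cc1cc(O[Si](C(C)C)(C(C)C)C(C)C)c(O[Si](C(C)C)(C(C)C)C(C)C)cc1O | intermediate
18 | 2-(methoxymethoxy)-4,5-bis(triisopropylsilyloxy)benzaldehyde | COCOc1cc(O[Si](C(C)C)(C(C)C)C(C)C)c(O[Si](C(C)C)(C(C)C)C(C)C)cc1C=O | intermediate
19 | 2-(methoxymethoxy)-4,5-bis(triisopropylsilyloxy)benzoic acid | COCOc1cc(O[Si](C(C)C)(C(C)C)C(C)C)c(O[Si](C(C)C)(C(C)C)C(C)C)cc1C(=O)O | intermediate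
20 | acid chloride: 2-(methoxymethoxy)-4,5-bis(triisopropylsilyloxy)benzoyl chloride (formed in the flask) | COCOc1cc(O[Si](C(C)C)(C(C)C)C(C)C)c(O[Si](C(C)C)(C(C)C)C(C)C)cc1C(=O)Cl | intermediate
21 | 1-[5-hydroxy-2,2-dimethyl-8-(3-methylbut-2-enyl)-7-(triisopropylsilyloxy)-2H-chromen-6-yl]-3-[2-(methoxymethoxy)-4,5-bis(triisopropylsilyloxy)phenyl]propane-1,3-dione | COCOc1cc(O[Si](C(C)C)(C(C)C)C(C)C)c(O[Si](C(C)C)(C(C)C)C(C)C)cc1C(=O)CC(=O)c1c(O)c2C=CC(C)(C)Oc2c(CC=C(C)C)c1O[Si](C(C)C)(C(C)C)C(C)C | intermediate
22 | 3-methylbuta-1,2-diene | CC(C)=C=C | starting material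
23 | tertiary allylic dibromide: 2,3-dibromo-3-methylbut-1-ene (formed in the flask) | C=C(Br)C(C)(C)Br | intermediate
24 | 1,2-dibromo-3-methylbut-2-ene | CC(C)=C(Br)CBr | intermediate
25 | 2-(2-bromo-3-methylbut-2-enyl)-1-[5-hydroxy-2,2-dimethyl-8-(3-methylbut-2-enyl)-7-(triisopropylsilyloxy)-2H-chromen-6-yl]-3-[2-(methoxymethoxy)-4,5-bis(triisopropylsilyloxy)phenyl]propane-1,3-dione, racemic | COCOc1cc(O[Si](C(C)C)(C(C)C)C(C)C)c(O[Si](C(C)C)(C(C)C)C(C)C)cc1C(=O)C(CC(Br)=C(C)C)C(=O)c1c(O)c2C=CC(C)(C)Oc2c(CC=C(C)C)c1O[Si](C(C)C)(C(C)C)C(C)C | intermediate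
26 | methoxymethyl flavone: 3-(2-bromo-3-methylbut-2-enyl)-2-[2-(methoxymethoxy)-4,5-bis(triisopropylsilyloxy)phenyl]-8,8-dimethyl-6-(3-methylbut-2-enyl)-5-(triisopropylsilyloxy)-4H,8H-pyrano[2,3-h]chromen-4-one (formed in the flask) | CC(C)=CCc1c(O[Si](C(C)C)(C(C)C)C(C)C)c2c(=O)c(CC(Br)=C(C)C)c(-c3cc(O[Si](C(C)C)(C(C)C)C(C)C)c(O[Si](C(C)C)(C(C)C)C(C)C)cc3OCOC)oc2c2C=CC(C)(C)Oc12 | intermediate
27 | 3-(2-bromo-3-methylbut-2-enyl)-2-[2-hydroxy-4,5-bis(triisopropylsilyloxy)phenyl]-8,8-dimethyl-6-(3-methylbut-2-enyl)-5-(triisopropylsilyloxy)-4H,8H-pyrano[2,3-h]chromen-4-one | CC(C)=CCc1c(O[Si](C(C)C)(C(C)C)C(C)C)c2c(=O)c(CC(Br)=C(C)C)c(-c3cc(O[Si](C(C)C)(C(C)C)C(C)C)c(O[Si](C(C)C)(C(C)C)C(C)C)cc3O)oc2c2C=CC(C)(C)Oc12 | intermediate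
28 | 5,4′,5′-tris-O-(triisopropylsilyl)isocycloheterophyllin (the target with its three hydroxyls as triisopropylsilyl ethers) | CC(C)=CCc1c2c(c3oc4c(c(=O)c3c1O[Si](C(C)C)(C(C)C)C(C)C)CC(=C(C)C)Oc1cc(O[Si](C(C)C)(C(C)C)C(C)C)c(O[Si](C(C)C)(C(C)C)C(C)C)cc1-4)C=CC(C)(C)O2 | intermediate
29 | isocycloheterophyllin | CC(C)=CCc1c2c(c3oc4c(c(=O)c3c1O)CC(=C(C)C)Oc1cc(O)c(O)cc1-4)C=CC(C)(C)O2 | target

## Step count and least certain steps

Total step count: 14. Longest linear sequence: 10 steps (1, 2, 3, 4, 5, 9, 11, 12, 13, 14). The ring B acid (steps 6–8) and the dibromide (step 10) are side branches.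

**Step 2 (key step).** The vinylogous-ester stabilisation of 5 may slow its ring opening. The temperature then needed could rearrange 4 to a silylketene, dimerise 6, or let 6 acylate the product phenol. The fallback generates 6 without the cyclobutenone; it sets out from 4 and comes back to the route at 10. Commercial ethyl (E)-3-ethoxybut-2-enoate is saponified to (E)-3-ethoxybut-2-enoic acid F1, which oxalyl chloride converts into (E)-3-ethoxybut-2-enoyl chloride F2. Slow addition of F2 to Et3N and 4 in toluene at room temperature effects 1,4-dehydrochlorination to 6, which 4 traps as 7, and gentle warming then carries 7 through 8 and 9 to 10.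

**Step 1.** Dibromomethyllithium may deprotonate the doubly activated α-CH2 of 1 instead of adding to the carbonyl, and the double bond may then move into conjugation. The fallback avoids the ester enolate; it sets out from 1 and comes back to the route at 4. DIBAL-H at −78 °C reduces 1 to 4-methylpent-3-enal F3, and Corey–Fuchs olefination (CBr4, PPh3) gives 1,1-dibromo-5-methylhexa-1,4-diene F4. n-BuLi converts F4 into (5-methylhex-4-en-1-ynyl)lithium F5, which is oxidised in the same flask with lithium tert-butyl peroxide to ynolate 3 and silylated with TIPSCl to 4.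

**Step 4.** The acylating agent may attack the prenyl or chromene double bond, or substitution may be slow at a position flanked by ethoxy and the bulky silyloxy group. The fallback uses an electrophile that ignores isolated alkenes; it sets out from 13 and comes back to the route at 14. Vilsmeier–Haack formylation (POCl3, DMF) gives 5-ethoxy-2,2-dimethyl-8-(3-methylbut-2-enyl)-7-(triisopropylsilyloxy)-2H-chromene-6-carbaldehyde F6, MeMgBr adds to give the racemic carbinol 1-[5-ethoxy-2,2-dimethyl-8-(3-methylbut-2-enyl)-7-(triisopropylsilyloxy)-2H-chromen-6-yl]ethanol F7, and Dess–Martin periodinane oxidises F7 to 14.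

**Step 5.** The ketone is twisted out of the ring plane by its two ortho substituents, so dealkylation may be slow. Warming could then strip the silyl ether or ionise the tertiary allylic C–O bond of ring D. The fallback moves the dealkylation to a planar, better chelating formyl group; it sets out from 13 and comes back to the route at 15. Chromene 13 is formylated to F6 as described for step 4, and BCl3 at −78 °C then gives 5-hydroxy-2,2-dimethyl-8-(3-methylbut-2-enyl)-7-(triisopropylsilyloxy)-2H-chromene-6-carbaldehyde F8. Excess MeMgBr gives the racemic diol 6-(1-hydroxyethyl)-2,2-dimethyl-8-(3-methylbut-2-enyl)-7-(triisopropylsilyloxy)-2H-chromen-5-ol F9, and MnO2 oxidises the benzylic alcohol of F9 to 15.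

**Step 13.** Monovalent copper may fail to insert into the hindered, fully substituted alkenyl bromide. Protodebromination or base-induced loss of silyl groups would then take over. The fallback reverses the polarity of the alkenyl carbon; it sets out from 27 and comes back to the route at 28. Miyaura borylation (B2pin2, Pd(dppf)Cl2, KOAc, dioxane, 80 °C) gives the alkenyl pinacol boronate 2-[2-hydroxy-4,5-bis(triisopropylsilyloxy)phenyl]-8,8-dimethyl-6-(3-methylbut-2-enyl)-3-[3-methyl-2-(4,4,5,5-tetramethyl-1,3,2-dioxaborolan-2-yl)but-2-enyl]-5-(triisopropylsilyloxy)-4H,8H-pyrano[2,3-h]chromen-4-one F10, and oxidative Chan–Lam coupling (Cu(OAc)2, pyridine, air, molecular sieves, CH2Cl2, rt) closes ring E to 28.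

## Further compounds

F1 | step 2 | (E)-3-ethoxybut-2-enoic acid | CCO/C(C)=C/C(=O)O
F2 | step 2 | (E)-3-ethoxybut-2-enoyl chloride | CCO/C(C)=C/C(=O)Cl
F3 | step 1 | 4-methylpent-3-enal | CC(C)=CCC=O
F4 | step 1 | 1,1-dibromo-5-methylhexa-1,4-diene | CC(C)=CCC=C(Br)Br
F5 | step 1 | (5-methylhex-4-en-1-ynyl)lithium | [Li]C#CCC=C(C)C
F6 | step 4 | 5-ethoxy-2,2-dimethyl-8-(3-methylbut-2-enyl)-7-(triisopropylsilyloxy)-2H-chromene-6-carbaldehyde | CCOc1c(C=O)c(O[Si](C(C)C)(C(C)C)C(C)C)c(CC=C(C)C)c2OC(C)(C)C=Cc12
F7 | step 4 | 1-[5-ethoxy-2,2-dimethyl-8-(3-methylbut-2-enyl)-7-(triisopropylsilyloxy)-2H-chromen-6-yl]ethanol, racemic | CCOc1c(C(C)O)c(O[Si](C(C)C)(C(C)C)C(C)C)c(CC=C(C)C)c2OC(C)(C)C=Cc12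
F8 | step 5 | 5-hydroxy-2,2-dimethyl-8-(3-methylbut-2-enyl)-7-(triisopropylsilyloxy)-2H-chromene-6-carbaldehyde | O=Cc1c(O)c2C=CC(C)(C)Oc2c(CC=C(C)C)c1O[Si](C(C)C)(C(C)C)C(C)C
F9 | step 5 | 6-(1-hydroxyethyl)-2,2-dimethyl-8-(3-methylbut-2-enyl)-7-(triisopropylsilyloxy)-2H-chromen-5-ol, racemic | CC(O)c1c(O)c2C=CC(C)(C)Oc2c(CC=C(C)C)c1O[Si](C(C)C)(C(C)C)C(C)C
F10 | step 13 | 2-[2-hydroxy-4,5-bis(triisopropylsilyloxy)phenyl]-8,8-dimethyl-6-(3-methylbut-2-enyl)-3-[3-methyl-2-(4,4,5,5-tetramethyl-1,3,2-dioxaborolan-2-yl)but-2-enyl]-5-(triisopropylsilyloxy)-4H,8H-pyrano[2,3-h]chromen-4-one | CC(C)=CCc1c(O[Si](C(C)C)(C(C)C)C(C)C)c2c(=O)c(CC(B3OC(C)(C)C(C)(C)O3)=C(C)C)c(-c3cc(O[Si](C(C)C)(C(C)C)C(C)C)c(O[Si](C(C)C)(C(C)C)C(C)C)cc3O)oc2c2C=CC(C)(C)Oc12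
A1 | alternative 1 | 2-(3,4-dihydroxyphenyl)-5-hydroxy-3-(2-hydroxy-3-methylbut-3-enyl)-8,8-dimethyl-6-(3-methylbut-2-enyl)-4H,8H-pyrano[2,3-h]chromen-4-one, racemic | CC(C)=CCc1c2c(c3oc(-c4ccc(O)c(O)c4)c(CC(O)C(C)=C)c(=O)c3c1O)C=CC(C)(C)O2
A2 | alternative 1 | racemic isopropenyl allyl ether isomer of the target (ring E closed, double bond not yet conjugated with oxygen) | CC(C)=CCc1c2c(c3oc4c(c(=O)c3c1O)CC(C(C)=C)Oc1cc(O)c(O)cc1-4)C=CC(C)(C)O2
A3 | alternative 2 | methyl 2-[2-[3-[4-(tert-butyldimethylsilyloxy)-2,6-dihydroxyphenyl]-3-oxoprop-1-ynyl]-4,5-bis(triisopropylsilyloxy)phenoxy]-3-methylbut-2-enyl carbonate | COC(=O)OCC(=C(C)C)Oc1cc(O[Si](C(C)C)(C(C)C)C(C)C)c(O[Si](C(C)C)(C(C)C)C(C)C)cc1C#CC(=O)c1c(O)cc(O[Si](C)(C)C(C)(C)C)cc1O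
A4 | alternative 2 | oxepinoflavone core with 5-hydroxyl, 7-O-tert-butyldimethylsilyl and ring B bis(triisopropylsilyl) ethers, unsubstituted at C6 and C8 | O=c1c2c(oc3cc(O[Si](C)(C)C(C)(C)C)cc(O)c13)-c1cc(O[Si](C(C)C)(C(C)C)C(C)C)c(O[Si](C(C)C)(C(C)C)C(C)C)cc1OC(=C(C)C)C2
A5 | alternative 3 | oxepine-fused 4-pyranone carrying a methyl ester on the carbon that becomes C4a and a 6-methyl-2-oxohept-5-enyl chain on the carbon that becomes C8a, ring B as bis(tert-butyldimethylsilyl) ether | COC(=O)c1c(CC(=O)CCC=C(C)C)oc2c(c1=O)CC(=C(C)C)Oc1cc(O[Si](C)(C)C(C)(C)C)c(O[Si](C)(C)C(C)(C)C)cc1-2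
A6 | alternative 3 | 5,7-dihydroxy-6-prenyl oxepinoflavone with ring B bis(tert-butyldimethylsilyl) ether and C8 unsubstituted | CC(C)=CCc1c(O)cc2oc3c(c(=O)c2c1O)CC(=C(C)C)Oc1cc(O[Si](C)(C)C(C)(C)C)c(O[Si](C)(C)C(C)(C)C)cc1-3
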